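**Plan**
1. Retrosynthesis: the three phenolic OH groups are first masked as benzyl ethers. Then C3–C1' (ring C to ring B) and O1–C2 are cut together, which opens ring C to an o-hydroxyaryl enaminone (ring A part) and an arenediazonium salt (ring B part).
2. Enabling feature: C2=C3–C4=O of ring C is a vinylogous ester. With NMe2 in place of O1 on C2, C3 becomes the α-carbon of a push–pull alkene. The electron-rich ring B has the same (nucleophilic) polarity at C1', so it is delivered there as a σ-aryl radical (polarity reversal through N2+ and one-electron reduction).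
3. Ring A: phloroacetophenone is di-O-benzylated, hydroxylated para to the remaining chelated OH, and O-methylated. This puts OMe between the two OBn groups and leaves exactly one free OH, so ring C can close only to the 6-methoxy isomer.
4. Ring B: C1' lies para to the 4'-OMe and between two CH groups, which is the carboxyl position of 3-hydroxy-4,5-dimethoxybenzoic acid. The sequence is benzyl ether, Curtius rearrangement, aniline, diazonium tetrafluoroborate.
5. Forward order: rings A and B are bought as arenes, ring C arises in the coupling step, and one hydrogenolysis ends the route.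
6. Stereochemistry (remark): irigenin has no stereocentre, and the C3–C1' axis (H at both 2' and 6') rotates freely. The SMILES describes one achiral compound and nothing has to be set.

Key step: step 8

**Step 1**
Reactants: 1 2,4,6-trihydroxyacetophenone (phloroacetophenone)
Product: 2 1-[2,4-bis(benzyloxy)-6-hydroxyphenyl]ethan-1-one
Conditions: BnBr (2.05 equiv), K2CO3 (2.2 equiv), DMF, 25→60 °C
Reagents that add atoms: benzyl bromide, BrCc1ccccc1
Why: Williamson ether synthesis: with two equivalents of bromide the 4-OH and one of the two equivalent ortho OH groups should be alkylated, while the last OH is tied to the acetyl carbonyl by a strong hydrogen bond and stays free.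

**Step 2**
Reactants: 2 1-[2,4-bis(benzyloxy)-6-hydroxyphenyl]ethan-1-one
Product: 4 1-[2,4-bis(benzyloxy)-3,6-dihydroxyphenyl]ethan-1-one, via aryl potassium sulfate 3 (not isolated)
Conditions: K2S2O8 (1.1 equiv), aq KOH, pyridine, 0→20 °C; HCl to pH 4, unchanged 2 extracted; aqueous layer, 2 M HCl, 80 °C, N2
Reagents that add atoms: potassium peroxodisulfate, [K+].[K+].[O-]S(=O)(=O)OOS(=O)(=O)[O-]
Why: Elbs persulfate oxidation: the phenolate of 2 should attack the peroxide oxygen of the persulfate through its only free para carbon (C3, between the two benzyloxy groups) to give sulfate 3, whose acid hydrolysis (S–O cleavage) frees the hydroquinone while the benzyl ethers tolerate both aqueous stages.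

**Step 3**
Reactants: 4 1-[2,4-bis(benzyloxy)-3,6-dihydroxyphenyl]ethan-1-one
Product: 5 1-[2,4-bis(benzyloxy)-6-hydroxy-3-methoxyphenyl]ethan-1-one
Conditions: MeI (1.05 equiv), K2CO3 (1.1 equiv), acetone, N2, 25→45 °C
Reagents that add atoms: iodomethane, CI
Why: Chemoselective Williamson methylation: the new 3-OH is an ordinary phenol whereas the 6-OH is deactivated by chelation to the ketone, so one equivalent of MeI should methylate only O-3, as is usual for 2,5-dihydroxyacetophenones.

**Step 4**
Reactants: 5 1-[2,4-bis(benzyloxy)-6-hydroxy-3-methoxyphenyl]ethan-1-one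
Product: 6 (E)-1-[2,4-bis(benzyloxy)-6-hydroxy-3-methoxyphenyl]-3-(dimethylamino)prop-2-en-1-one
Conditions: DMF-DMA (2.5 equiv), toluene, 95 °C
Reagents that add atoms: N,N-dimethylformamide dimethyl acetal, COC(OC)N(C)C
Why: Condensation of a methyl ketone with an amide acetal: the acetyl CH3 is the only acidic C–H site, loss of two MeOH should give the conjugated (E)-enaminone, and the chelated phenol and the ethers are inert under these neutral conditions.

**Step 5**
Reactants: 7 3-hydroxy-4,5-dimethoxybenzoic acid
Product: 9 3-(benzyloxy)-4,5-dimethoxybenzoic acid, via benzyl ester 8 (not isolated)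
Conditions: BnBr (2.2 equiv), K2CO3 (2.5 equiv), DMF, 60 °C; then 2 M aq NaOH, MeOH, 60 °C; HCl work-up
Reagents that add atoms: benzyl bromide, BrCc1ccccc1; sodium hydroxide, [Na+].[OH-]
Why: Williamson etherification together with carboxylate alkylation gives 8, and saponification (BAc2) in the same flask should cleave only the ester, since aryl benzyl and aryl methyl ethers are stable to hydroxide.

**Step 6**
Reactants: 9 3-(benzyloxy)-4,5-dimethoxybenzoic acid
Product: 12 3-(benzyloxy)-4,5-dimethoxyaniline, via acyl azide 10 (not isolated), via aryl isocyanate 11 (not isolated)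
Conditions: DPPA (1.1 equiv), Et3N (1.2 equiv), toluene, 20→90 °C; then added to 2 M aq NaOH (excess), THF, 0→20 °C
Reagents that add atoms: diphenylphosphoryl azide (DPPA), [N-]=[N+]=NP(=O)(Oc1ccccc1)Oc1ccccc1
Why: Curtius rearrangement: DPPA converts the carboxylate into acyl azide 10, which on heating loses N2 with aryl migration to isocyanate 11, and an excess of hydroxide should outrun the product amine in attacking 11, so that hydrolysis with loss of the carbonyl carbon follows rather than urea formation.

**Step 7**
Reactants: 12 3-(benzyloxy)-4,5-dimethoxyaniline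
Product: 13 3-(benzyloxy)-4,5-dimethoxybenzenediazonium tetrafluoroborate
Conditions: 48% aq HBF4 (2.5 equiv), t-BuONO (1.3 equiv), EtOH, −5→0 °C; precipitation with Et2O, kept cold and dark
Reagents that add atoms: tert-butyl nitrite, CC(C)(C)ON=O; tetrafluoroboric acid, [H+].F[B-](F)(F)F
Why: Diazotisation of an aniline with an alkyl nitrite in the presence of HBF4 should give the sparingly soluble, storable tetrafluoroborate, the ethers being inert to cold dilute acid.

**Step 8**
Reactants: 6 (E)-1-[2,4-bis(benzyloxy)-6-hydroxy-3-methoxyphenyl]-3-(dimethylamino)prop-2-en-1-one; 13 3-(benzyloxy)-4,5-dimethoxybenzenediazonium tetrafluoroborate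
Product: 16 5,7-bis(benzyloxy)-3-[3-(benzyloxy)-4,5-dimethoxyphenyl]-6-methoxy-4H-chromen-4-one (tri-O-benzylirigenin), via iminium tetrafluoroborate 14 (not isolated), via 2-(dimethylamino)isoflavanone 15 (not isolated)
Conditions: 13 (1.5 equiv, added in MeCN over 2 h), [Ru(bpy)3](PF6)2 (1 mol %), degassed MeCN, blue LEDs (450 nm), 20 °C, no base
Reagents that add atoms: none
Why: Excited Ru(bpy)3(2+) reduces 13 by one electron, N2 leaves, and the σ-aryl radical centred on the future C1' adds to the α-carbon of the push–pull enaminone 6 (the future C3), the only mode that places the spin next to NMe2; the strongly reducing α-amino radical is then oxidised by Ru(III) or by a further molecule of 13 (chain) to iminium salt 14. The single free phenol oxygen (future O1) closes ring C on the iminium carbon (future C2) in a 6-exo-trig mode to aminal 15, and loss of Me2NH across C2–C3 gives the 4-pyranone, so the C3–C1' and O1–C2 bonds arise in one operation. The closest known reaction type is the visible-light arylation/chromone annulation of o-hydroxyaryl enaminones with arenediazonium salts, a Meerwein-type radical arylation. The sp3 centres at C2 and C3 in 14 and 15 are transient and are erased by the elimination, so no stereocontrol is needed. The radical path has to beat ionic azo coupling, which should be secured by the weakly electrophilic p-methoxy-substituted diazonium ion, its slow addition and the absence of base (the liberated Me2NH stays protonated by the acid formed and cannot give a triazene). Ring closure has to use the right oxygen, which is secured because the other ortho oxygen carries benzyl, fixing the 6-methoxy and excluding the 8-methoxy pattern.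

**Step 9**
Reactants: 16 tri-O-benzylirigenin
Product: 17 irigenin, 5,7-dihydroxy-3-(3-hydroxy-4,5-dimethoxyphenyl)-6-methoxy-4H-chromen-4-one
Conditions: H2 (1 atm), 10% Pd/C, THF–MeOH, 20 °C, stopped after uptake of 3 equiv H2
Reagents that add atoms: none
Why: Catalytic hydrogenolysis of the three O-benzyl groups should run under neutral conditions faster than saturation of the trisubstituted vinylogous-ester C2=C3 bond, leaves the three methyl ethers untouched and avoids the strong acid that could open ring C and reclose it to the 8-methoxy isomer (Wessely–Moser rearrangement).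

**Compound list**
1 | 2,4,6-trihydroxyacetophenone | CC(=O)c1c(O)cc(O)cc1O | starting material
2 | 1-[2,4-bis(benzyloxy)-6-hydroxyphenyl]ethan-1-one | CC(=O)c1c(O)cc(OCc2ccccc2)cc1OCc1ccccc1 | intermediate
3 | potassium 3-acetyl-2,6-bis(benzyloxy)-4-hydroxyphenyl sulfate (not isolated) | CC(=O)c1c(O)cc(OCc2ccccc2)c(OS(=O)(=O)[O-])c1OCc1ccccc1.[K+] | intermediate
4 | 1-[2,4-bis(benzyloxy)-3,6-dihydroxyphenyl]ethan-1-one | CC(=O)c1c(O)cc(OCc2ccccc2)c(O)c1OCc1ccccc1 | intermediate
5 | 1-[2,4-bis(benzyloxy)-6-hydroxy-3-methoxyphenyl]ethan-1-one | CC(=O)c1c(O)cc(OCc2ccccc2)c(OC)c1OCc1ccccc1 | intermediate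
6 | (E)-1-[2,4-bis(benzyloxy)-6-hydroxy-3-methoxyphenyl]-3-(dimethylamino)prop-2-en-1-one | CN(C)/C=C/C(=O)c1c(O)cc(OCc2ccccc2)c(OC)c1OCc1ccccc1 | intermediate
7 | 3-hydroxy-4,5-dimethoxybenzoic acid | COc1cc(C(=O)O)cc(O)c1OC | starting material
8 | benzyl 3-(benzyloxy)-4,5-dimethoxybenzoate (not isolated) | COc1cc(C(=O)OCc2ccccc2)cc(OCc2ccccc2)c1OC | intermediate
9 | 3-(benzyloxy)-4,5-dimethoxybenzoic acid | COc1cc(C(=O)O)cc(OCc2ccccc2)c1OC | intermediate
10 | 3-(benzyloxy)-4,5-dimethoxybenzoyl azide (not isolated) | COc1cc(C(=O)N=[N+]=[N-])cc(OCc2ccccc2)c1OC | intermediate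
11 | 1-(benzyloxy)-5-isocyanato-2,3-dimethoxybenzene (not isolated) | COc1cc(N=C=O)cc(OCc2ccccc2)c1OC | intermediate
12 | 3-(benzyloxy)-4,5-dimethoxyaniline | COc1cc(N)cc(OCc2ccccc2)c1OC | intermediate
13 | 3-(benzyloxy)-4,5-dimethoxybenzenediazonium tetrafluoroborate | COc1cc([N+]#N)cc(OCc2ccccc2)c1OC.F[B-](F)(F)F | intermediate
14 | α-aryl-β-oxo iminium tetrafluoroborate, N-{2-[3-(benzyloxy)-4,5-dimethoxyphenyl]-3-[2,4-bis(benzyloxy)-6-hydroxy-3-methoxyphenyl]-3-oxopropylidene}-N-methylmethanaminium tetrafluoroborate (racemic, transient, not isolated) | C[N+](C)=CC(c1cc(OC)c(OC)c(OCc2ccccc2)c1)C(=O)c1c(O)cc(OCc2ccccc2)c(OC)c1OCc1ccccc1.F[B-](F)(F)F | intermediate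
15 | 5,7-bis(benzyloxy)-3-[3-(benzyloxy)-4,5-dimethoxyphenyl]-2-(dimethylamino)-6-methoxychroman-4-one (stereoisomer mixture, transient, not isolated) | CN(C)C1Oc2cc(OCc3ccccc3)c(OC)c(OCc3ccccc3)c2C(=O)C1c1cc(OC)c(OC)c(OCc2ccccc2)c1 | intermediate
16 | 5,7-bis(benzyloxy)-3-[3-(benzyloxy)-4,5-dimethoxyphenyl]-6-methoxy-4H-chromen-4-one | COc1cc(cc(OCc2ccccc2)c1OC)-c1coc2cc(OCc3ccccc3)c(OC)c(OCc3ccccc3)c2c1=O | intermediate
17 | irigenin | COc1cc(-c2coc3cc(O)c(OC)c(O)c3c2=O)cc(O)c1OC | target

**Step count**
Total step count: 9. Longest linear sequence: 6 (steps 1, 2, 3, 4, 8, 9). The ring B branch (steps 5–7) joins at step 8.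

**Steps most likely to fail**

Step 8.
- What may go wrong: ionic azo coupling of the diazonium ion at the enaminone α-carbon or at the free C–H of ring A may outrun radical formation.
- The aryl radical may be lost by hydrogen abstraction.
- Traces of acid may cyclise the enaminone without arylation.
- Fallback: it sets out from 6 and 13 and returns at 16, replacing the radical union by a two-electron cross-coupling on a preformed ring C.
- Enaminone 6 is cyclised with I2 in CHCl3 at 20 °C (iodocyclisation with loss of the amine) to 5,7-bis(benzyloxy)-3-iodo-6-methoxy-4H-chromen-4-one F1.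
- Diazonium salt 13 is converted with B2pin2 (eosin Y, MeCN, green light, Sandmeyer-type borylation) into 2-[3-(benzyloxy)-4,5-dimethoxyphenyl]-4,4,5,5-tetramethyl-1,3,2-dioxaborolane F2.
- Suzuki–Miyaura coupling of the two (Pd(dppf)Cl2, K2CO3, dioxane–H2O, 80 °C) should give 16.

Step 2.
- What may go wrong: conversion may be low because the lipophilic phenolate dissolves poorly.
- The phenolate may be over-oxidised to polymeric material.
- Partial debenzylation may occur during the acid hydrolysis.
- Fallback: it sets out from 2 and returns at 4, replacing the persulfate substitution by oxidative dearomatisation and re-reduction.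
- Phenol 2 is oxidised with PhI(OCOCF3)2 in MeCN–H2O at 0 °C to 2-acetyl-3,5-bis(benzyloxy)cyclohexa-2,5-diene-1,4-dione F3.
- F3 is shaken with aqueous Na2S2O4 in EtOAc to give hydroquinone 4.

Step 9.
- What may go wrong: saturation of the C2=C3 bond may compete with slow cleavage of the hindered 5-O-benzyl group.
- Fallback: it sets out from 16 and returns at 17, replacing hydrogenolysis by Lewis-acid ether cleavage with a cation trap (BCl3, pentamethylbenzene, CH2Cl2, −78 °C, MeOH quench).
- At this temperature the methyl ethers and ring C should survive. The fallback makes no new compound (F0).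

**Further compounds**
F1 | step 8 | 5,7-bis(benzyloxy)-3-iodo-6-methoxy-4H-chromen-4-one | COc1c(OCc2ccccc2)cc2occ(I)c(=O)c2c1OCc1ccccc1
F2 | step 8 | 2-[3-(benzyloxy)-4,5-dimethoxyphenyl]-4,4,5,5-tetramethyl-1,3,2-dioxaborolane | COc1cc(B2OC(C)(C)C(C)(C)O2)cc(OCc2ccccc2)c1OC
F3 | step 2 | 2-acetyl-3,5-bis(benzyloxy)cyclohexa-2,5-diene-1,4-dione | CC(=O)C1=C(OCc2ccccc2)C(=O)C(OCc2ccccc2)=CC1=O
F0 | step 9 | none | none
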